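Retrosynthetic cuts, in order: the enol-ester O–C(=O) bond (senecioyl group off), the C2' carbonyl oxygen (back to CH2), the pyranone ring at O1–C2 and C3=C4, the O7–CH3 bond, and last the benzene ring at C4a–C5 and C7–C8.
Enabling feature: around the carbocycle of the coumarin the substituents alternate as in a polyketide. C4a holds carbon C4, C8a holds O1, C8 holds the ketone carbon C1', C7 holds the methoxy oxygen, and C5 and C6 are bare CH. So C4–C4a–C8a–C8–C1' maps onto an ester-terminated 1,3,5-tricarbonyl chain and C5–C6–C7 onto a propiolate ester.
Forward order: the open chain is joined by γ-acylation of acetoacetate dianion, and the benzene ring arises first by a (3+3) Michael–Claisen annulation. The pyranone ring follows by Wittig lactonisation after O7-methylation and ester-to-aldehyde adjustment, and the side chain is finished by α-oxidation and enol O-acylation.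
Stereochemistry: the target has no stereocentre, C3=C4 is cis by ring constraint and the enol-ester alkene ends in CMe2, so nothing has to be controlled. The one carbinol centre that appears on hydride reduction is racemic and is erased by the next oxidation.

Key step: step 2

Remark: β-dicarbonyl compounds are drawn as keto tautomers and the anions formed in the flask as discrete salts. Locants C2 to C5 in steps 1 and 2 count along the dioxoester chain from the ester carbon; all other locants follow the coumarin.

Step 1
Reactants: 1 methyl acetoacetate; 2 methyl 3-methylbutanoate
Product: 4 methyl 7-methyl-3,5-dioxooctanoate, via acetoacetate dianion 3 (not isolated)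
Conditions: 1 (2 equiv), NaH, THF, 0 °C; n-BuLi, 0 °C; then 2 (1 equiv), 0 °C to rt; aq. HCl
Reagents that add atoms: none
Why: γ-Selective Claisen-type acylation of a β-keto ester dianion, in which the terminal carbanion of 3 (the last formed and least stabilised site) attacks the ester carbonyl of 2, while the second equivalent of 3 takes up the acidic C4 proton of the product so that the acylation can run to completion.

Step 2
Reactants: 4 methyl 7-methyl-3,5-dioxooctanoate; 5 methyl propiolate
Product: 8 methyl 2,4-dihydroxy-3-(3-methylbutanoyl)benzoate, via dioxoester dianion 6 (not isolated), via Michael adduct 7 (not isolated)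
Conditions: NaH (1.0 equiv), THF, 0 °C; n-BuLi (1.0 equiv), −78 to 0 °C; 5 (1.0 equiv, slow addition), −78 to 0 °C; then MeOH, 60 °C; aq. HCl
Reagents that add atoms: none
Why: NaH removes the proton between the two ketones (chain C4) and n-BuLi the one between ketone and ester (chain C2), and the later-formed, less stabilised C2 carbanion of 6 adds to the β-carbon of 5, which makes the future C4a–C5 bond. The allenolate picks up the now very acidic C2 proton to give the anion of 7, a delocalised glutaconate whose C=C bond turns freely into the Z arrangement, and the diketone carbanion C4 then attacks the acrylate ester carbonyl in a 6-exo-trig Claisen (Dieckmann-type) closure that makes the future C7–C8 bond, expels methoxide and, after one more proton loss, leaves the six-membered carbocycle as the aromatic resorcinol bis-phenoxide without any new stereocentre. The closest known reaction type is the Michael addition–Dieckmann resorcinol annulation of 3-oxoglutarate anions with alkynoates, here run with a ketone in place of one ester. Regioselectivity of the Michael step (C2, not C4) is needed and is secured by using the complete dianion in a medium whose only conjugate acids are H2 and butane, and by adding one equivalent of 5 slowly at −78 °C so that deprotonation of the alkyne C–H and double addition stay behind. Chemoselectivity of the closure (carbon, not the C3 enolate oxygen) is needed as well and is secured thermodynamically, because a 2-pyranone is reopened by methoxide while aromatisation is irreversible. Methanol goes in only after the C–C bond of the Michael step is in place, where it shuttles protons so that the acrylate ester is not held as an unreactive vinylogous enolate.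

Step 3
Reactants: 8 methyl 2,4-dihydroxy-3-(3-methylbutanoyl)benzoate
Product: 9 methyl 2-hydroxy-4-methoxy-3-(3-methylbutanoyl)benzoate
Conditions: MeI (1.1 equiv), K2CO3 (1.1 equiv), acetone, rt to 40 °C
Reagents that add atoms: iodomethane, CI
Why: Williamson ether synthesis under mild carbonate conditions, in which the C4 hydroxyl (one free ortho position, para to the ester) is the more accessible and more acidic site whereas the C2 hydroxyl is wedged between two carbonyl groups that both chelate it, so one equivalent of MeI should alkylate only the future O7.

Step 4
Reactants: 9 methyl 2-hydroxy-4-methoxy-3-(3-methylbutanoyl)benzoate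
Product: 10 6-(hydroxymethyl)-2-(1-hydroxy-3-methylbutyl)-3-methoxyphenol (racemic)
Conditions: LiAlH4, THF, 0 °C to rt; Na2SO4·10H2O
Reagents that add atoms: none
Why: Hydride reduction with LiAlH4 takes the ester to the primary alcohol and unavoidably the ketone to a racemic secondary alcohol, which does no harm because both carbinols are benzylic and are reoxidised together in step 5, while the low temperature and the non-acidic quench guard against loss of benzylic oxygen through an o-quinone methide.

Step 5
Reactants: 10 6-(hydroxymethyl)-2-(1-hydroxy-3-methylbutyl)-3-methoxyphenol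
Product: 11 2-hydroxy-4-methoxy-3-(3-methylbutanoyl)benzaldehyde
Conditions: activated MnO2 (excess), CH2Cl2, rt to reflux
Reagents that add atoms: none
Why: MnO2 oxidation of benzylic alcohols converts both carbinols in one operation, tolerates the free phenol (it is the usual passage from salicyl alcohols to salicylaldehydes) and erases the transient stereocentre.

Step 6
Reactants: 11 2-hydroxy-4-methoxy-3-(3-methylbutanoyl)benzaldehyde
Product: 14 7-methoxy-8-(3-methylbutanoyl)-2H-chromen-2-one, via E-cinnamate 12 (not isolated), via Z-cinnamate 13 (not isolated)
Conditions: Ph3P=CHCO2Et, PhNEt2, reflux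
Reagents that add atoms: ethyl (triphenylphosphoranylidene)acetate, CCOC(=O)C=P(c1ccccc1)(c1ccccc1)c1ccccc1
Why: Wittig olefination of the aldehyde (the hindered ketone is inert to a stabilised ylide) gives mainly 12, which at the boiling point of diethylaniline isomerises to 13 and lactonises through the neighbouring phenol, the established one-pot passage from salicylaldehydes to 3,4-unsubstituted coumarins.

Step 7
Reactants: 14 7-methoxy-8-(3-methylbutanoyl)-2H-chromen-2-one
Product: 15 1-(7-methoxy-2-oxo-2H-chromen-8-yl)-3-methylbutane-1,2-dione
Conditions: SeO2, 1,4-dioxane/H2O, reflux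
Reagents that add atoms: selenium dioxide, O=[Se]=O
Why: Riley oxidation, in which SeO2 attacks the enol of the aryl alkyl ketone at its only α-methylene group and delivers the 1,2-diketone, while the coumarin has no allylic or other enolisable C–H and is left alone.

Step 8
Reactants: 15 1-(7-methoxy-2-oxo-2H-chromen-8-yl)-3-methylbutane-1,2-dione; 16 3-methylbut-2-enoyl chloride (senecioyl chloride)
Product: 18 kimcuongin, via potassium enolate 17 (not isolated)
Conditions: KN(SiMe3)2, THF, −78 °C; then 16, −78 to 0 °C
Reagents that add atoms: none
Why: Enolate O-acylation, favoured because the diketone has a single enolisable hydrogen (the isopropyl CH), the fully substituted carbon terminus of 17 is too hindered for C-acylation by the hard acid chloride, and the absence of a tertiary amine avoids the vinylketene pathway that would move the senecioyl double bond out of conjugation.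

Compound list
1 | methyl acetoacetate | COC(=O)CC(C)=O | starting material
2 | methyl 3-methylbutanoate | COC(=O)CC(C)C | starting material
3 | sodium lithium dianion of methyl acetoacetate (not isolated) | [Na+].[Li+].COC([O-])=CC([O-])=C | intermediate
4 | methyl 7-methyl-3,5-dioxooctanoate | COC(=O)CC(=O)CC(=O)CC(C)C | intermediate
5 | methyl propiolate | C#CC(=O)OC | starting material
6 | sodium lithium 2,4-dianion of methyl 7-methyl-3,5-dioxooctanoate (not isolated) | [Na+].[Li+].COC([O-])=CC(=O)C=C([O-])CC(C)C | intermediate
7 | dimethyl 4-(5-methyl-3-oxohexanoyl)pent-2-enedioate, present as its anion with interconverting E and Z forms (not isolated) | COC(=O)C=CC(C(=O)OC)C(=O)CC(=O)CC(C)C | intermediate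
8 | methyl 2,4-dihydroxy-3-(3-methylbutanoyl)benzoate | COC(=O)c1ccc(O)c(C(=O)CC(C)C)c1O | intermediate
9 | methyl 2-hydroxy-4-methoxy-3-(3-methylbutanoyl)benzoate | COC(=O)c1ccc(OC)c(C(=O)CC(C)C)c1O | intermediate
10 | 6-(hydroxymethyl)-2-(1-hydroxy-3-methylbutyl)-3-methoxyphenol, racemic | OCc1ccc(OC)c(C(O)CC(C)C)c1O | intermediate
11 | 2-hydroxy-4-methoxy-3-(3-methylbutanoyl)benzaldehyde | O=Cc1ccc(OC)c(C(=O)CC(C)C)c1O | intermediate
12 | ethyl (2E)-3-[2-hydroxy-4-methoxy-3-(3-methylbutanoyl)phenyl]prop-2-enoate (not isolated) | CCOC(=O)/C=C/c1ccc(OC)c(C(=O)CC(C)C)c1O | intermediate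
13 | ethyl (2Z)-3-[2-hydroxy-4-methoxy-3-(3-methylbutanoyl)phenyl]prop-2-enoate (not isolated) | CCOC(=O)/C=C\c1ccc(OC)c(C(=O)CC(C)C)c1O | intermediate
14 | 7-methoxy-8-(3-methylbutanoyl)-2H-chromen-2-one | COc1ccc2ccc(=O)oc2c1C(=O)CC(C)C | intermediate
15 | 1-(7-methoxy-2-oxo-2H-chromen-8-yl)-3-methylbutane-1,2-dione | COc1ccc2ccc(=O)oc2c1C(=O)C(=O)C(C)C | intermediate
16 | 3-methylbut-2-enoyl chloride | CC(C)=CC(=O)Cl | starting material
17 | potassium 1-(7-methoxy-2-oxo-2H-chromen-8-yl)-3-methyl-1-oxobut-2-en-2-olate (not isolated) | [K+].COc1ccc2ccc(=O)oc2c1C(=O)C([O-])=C(C)C | intermediate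
18 | kimcuongin, 1-(7-methoxy-2-oxo-2H-chromen-8-yl)-3-methyl-1-oxobut-2-en-2-yl 3-methylbut-2-enoate | COc1ccc2ccc(=O)oc2c1C(=O)C(OC(=O)C=C(C)C)=C(C)C | target

Total step count: 8. Longest linear sequence: 8 steps (1 to 18).

Steps most likely to fail

Step 2. Proton transfer from the alkyne C–H of 5 to dianion 6 may outrun conjugate addition. The monoanion so returned reacts through C4 and erodes the regiochemistry. Claisen closure may also lag behind O-lactonisation or oligomerisation of the propiolate. The fallback forms the same two ring bonds in separate operations, so that only one carbon nucleophile is present at a time. It sets out from 1 and 5. Base-catalysed Michael addition (cat. NaOMe, MeOH) at the only active methylene group of 1, with lactonisation on heating in the same flask, should give methyl 6-methyl-2-oxo-2H-pyran-5-carboxylate F1. Lateral deprotonation of its C6 methyl group with LiN(SiMe3)2 (2 equiv, THF, −78 °C) and Claisen acylation with 2 should give methyl 6-(4-methyl-2-oxopentyl)-2-oxo-2H-pyran-5-carboxylate F2. NaOMe in hot MeOH then opens the lactone to the Z-configured anion of 7, which closes the C7–C8 bond. The fallback comes back to the route at 8.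

Step 8. C-acylation of the enolate may compete. The enolate may also dehydrochlorinate 16 to a vinylketene, which would transfer a deconjugated acyl group, or it may attack the coumarin of a second molecule. The fallback replaces the metal enolate by a neutral enol derivative. It sets out from 15, which on soft enolisation (Me3SiOTf, Et3N, CH2Cl2, 0 °C) should give 7-methoxy-8-[3-methyl-2-(trimethylsilyloxy)but-2-enoyl]-2H-chromen-2-one F3. Halide exchange on 16 with KF in MeCN should give 3-methylbut-2-enoyl fluoride F4. Fluoride-catalysed acyl transfer between F3 and F4 (cat. Bu4NF, THF) acylates the enol oxygen under nearly neutral conditions. The fallback comes back to the route at 18.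

Step 7. The twisted, doubly ortho-substituted ketone may enolise slowly, the side chain may be dehydrogenated towards the enone, or over-oxidation may cleave the C–C bond. The fallback installs the oxygen through an enol ether in place of selenium chemistry. It sets out from 14, which with Me3SiOTf and Et3N should give 7-methoxy-8-[(1Z)-3-methyl-1-(trimethylsilyloxy)but-1-en-1-yl]-2H-chromen-2-one F5. Rubottom oxidation (mCPBA, NaHCO3, CH2Cl2, then dilute HCl) at the electron-rich enol ether, not at the electron-poor C3=C4 bond, should give racemic 8-(2-hydroxy-3-methylbutanoyl)-7-methoxy-2H-chromen-2-one F6. Dess–Martin periodinane then oxidises the carbinol. The fallback comes back to the route at 15.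

Further compounds
F1 | step 2 | methyl 6-methyl-2-oxo-2H-pyran-5-carboxylate | COC(=O)C1=C(C)OC(=O)C=C1
F2 | step 2 | methyl 6-(4-methyl-2-oxopentyl)-2-oxo-2H-pyran-5-carboxylate | COC(=O)C1=C(CC(=O)CC(C)C)OC(=O)C=C1
F3 | step 8 | 7-methoxy-8-[3-methyl-2-(trimethylsilyloxy)but-2-enoyl]-2H-chromen-2-one | COc1ccc2ccc(=O)oc2c1C(=O)C(O[Si](C)(C)C)=C(C)C
F4 | step 8 | 3-methylbut-2-enoyl fluoride | CC(C)=CC(=O)F
F5 | step 7 | 7-methoxy-8-[(1Z)-3-methyl-1-(trimethylsilyloxy)but-1-en-1-yl]-2H-chromen-2-one | COc1ccc2ccc(=O)oc2c1/C(O[Si](C)(C)C)=C/C(C)C
F6 | step 7 | 8-(2-hydroxy-3-methylbutanoyl)-7-methoxy-2H-chromen-2-one, racemic | COc1ccc2ccc(=O)oc2c1C(=O)C(O)C(C)C
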